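**Analysis of the target**

The target is a cis-fused eremophilane-type decalin. Ring A is C1–C5 plus C10, with the ketone at C2 and the secondary methyl C15 on C4; ring B is C5–C10, with the isopropenyl group (C11–C13) on C7 and acyloxy groups on C8 and C9; the angular methyl C14 sits on the quaternary carbon C5. The six ring stereocentres are 4S,5R,7R,8R,9S,10S: C14, C15, H10 and the isopropenyl group lie on one face and the two ester oxygens on the other, so the C8/C9 diol is cis and trans to the C7 substituent. In the only ring B chair that avoids a 1,3-diaxial clash between C14 and the isopropenyl group, the C7 and C8 substituents are equatorial, ring A is folded under the α face (C4 axial on ring B), and O9 is axial and syn to C4. The sensitive functions are two different esters on a cis-diol (acyl migration once one hydroxyl is free), the conjugated E-tiglate, the α-stereocentre of the (R)-2-methylbutanoate, an acid-isomerisable 1,1-disubstituted alkene and an unhindered ketone. The synthesis is hard because of the vicinal C4/C5 pair with cis methyl groups and a quaternary carbon, the contiguous C7–C8–C9–C10 array, the need to tell O8 from O9, and the hindered axial O9 that carries the unsaturated ester. The strategy rests on the fact that O9 stands 1,4 to the C2 carbonyl oxygen along C9–C10–C1–C2. That spacing is what a reductive union of the β-carbon C10 of a C10=C1–C2=O enone with a C9 aldehyde leaves behind, and because C9–C10 is a ring B bond the same event closes ring B on a monocyclic ring A enone whose C5 side chain already carries C7 and C8.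

**Retrosynthetic reasoning**

Ester C–O bonds and the C2 mask. Target 31 is traced to its dioxolane 30, so that the ketone is unmasked last, when no hydroxyl is free and no acyl group can migrate. The O8–acyl bond of 30 is cut to alcohol 28 and acid 29, and the O9–acyl bond of silyl ether 27 is cut to alcohol 25 and tiglic acid 26. O9 is axial and hindered, so it is acylated first while O8 is still silylated; the saturated α-branched acid goes on afterwards under mild conditions. This gives full differentiation of the cis-diol without any selective acylation.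

C9–H bond. Alcohol 25 is traced to ketone 24, and 24 to the epimeric carbinol 23 and its parent ketone 22. The ketone is a funnel: whatever C9 configuration the ring closure delivers, oxidation removes it and a hydride delivered to the convex face of the locked cis-decalin installs the axial 9α alcohol. The C2 dioxolane is required so that this redox pair touches only C9.

C9–C10 bond (key disconnection). Cutting C9–C10 in 22 opens ring B and leads to enone-aldehyde 21. The cut is placed here because it is the only ring B bond whose formation uses the native C2 ketone (as an enone) and the native O9 (as an aldehyde oxygen), and because the tether from C5 forces the cis ring fusion. The forward reaction has to deliver one electron to the enone, join C10 to C9, and leave the C7 and C8 centres untouched.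

C9 aldehyde and O8 silyl ether. The aldehyde of 21 is traced to the terminal acetonide 20, and 20 to alcohol 19. C9 is carried as the carbinol carbon of a dioxolane, so that the aldehyde is released only immediately before the key step and the extra carbon is lost by oxidative glycol cleavage.

C7–C8 bond. Alcohol 19 is cut between C7 and C8 into allylic bromide 16 and (S)-glyceraldehyde acetonide 17. A γ-selective carbonyl allylation forms this bond, creates both stereocentres and converts a trisubstituted alkene into the isopropenyl group in one operation. The chiral aldehyde supplies the absolute sense, so ring B stereochemistry does not depend on relay from ring A.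

Allylic C–Br and C–O bonds. Bromide 16 comes from allylic alcohol 15, and 15 from the prenyl compound 14 by oxidation of the methyl group trans to the chain. This lets the quaternary carbon be built with a simple, reactive prenyl electrophile.

Carbonyl transposition. Enone 14 is traced to vinylogous thioester 12, in which the carbonyl sits on C10 and sulfur on C2. This places the future C5 next to a carbonyl, where it can be alkylated twice, and the forward reduction–hydrolysis moves the oxygen to C2.

C5–C6 and C5–C14 bonds. 12 is cut to 9 and prenyl bromide 10, and 9 to 7 by removal of the methyl group. The order (methyl first, prenyl second) is dictated by the need for C14 cis to C15: the second electrophile enters anti to C15.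

Ring A. Vinylogous thioester 7 comes from enone 4 by attaching an arylthio group to the β-carbon without moving the carbonyl. Enone 4 is cut into crotonaldehyde 1 and tert-butyl acetoacetate 2 by a catalytic asymmetric Michael addition and aldol condensation, which sets C4.

**Alternatives that were turned down**

Alternative 1: Ring A is disconnected at C3–C4 and C5–C10 in a [4+2] sense, after O9 has been tied to C6 through an ester. The dienophile is a tigloyl unit hanging from O9 (it supplies C4, C5, C6, C14 and C15), and the diene is a 2-silyloxydiene over C10, C1, C2 and C3. Heating or a Lewis acid would give the cis-fused lactone A1.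
- For: the E geometry of the dienophile translates directly into cis C14/C15, the tether relays the C9 configuration to C10, C5 and C4 in one step, the regiochemistry is locked, and the silyl enol ether is the C2 ketone in masked form. On relay of stereochemistry into ring A this plan is stronger than the chosen one.
- Against: an ester tether must leave its preferred conformation to reach the transition state, and an α,β-dimethyl acrylate is a poor dienophile. The forcing conditions that result endanger the silyloxydiene and the α-silyloxy centre. After the key step ring B is still open: C6–C7 must be made by attack of a side-chain enolate (with a regiochemistry question between C7 and the methyl group) on the lactone carbonyl, the oxygen on C6 must then be removed, and the side-chain ketone must become the isopropenyl group with C7 set late.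
- Comparison: the chosen strategy pays for ring A control with two ordinary enolate alkylations, but its ring closure completes the carbon skeleton with every carbon except C9 at its final oxidation level.

Alternative 2: Ring B is disconnected at C5–C6. An iron hydride made from an iron β-diketonate and a silane would transfer a hydrogen atom to an exocyclic C5 methylene, and the tertiary C5 radical would add to the terminal carbon C6 of a tethered α-methylene ketone to give A2.
- For: a tertiary radical forms a quaternary carbon with little sensitivity to crowding and without strong base. On that point it is stronger than an enolate alkylation. The C7 acetyl group can be equilibrated to the equatorial position.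
- Against: the planar C5 radical is not forced to one face, so the ring fusion and the C4/C5 relationship rest on a modest bias from the neighbouring methyl group. Simple reduction of the alkene competes with the 6-endo closure. After the key step the acetonide must be removed and O8 told apart from O9 by selective acylation, and an enolisable methyl ketone must be methylenated. The precursor also needs the C8–C9–C10 triad assembled on ring A beforehand.
- Comparison: the chosen strategy fixes C5 early on a small ring with a reactive allylic halide, closes ring B at a secondary carbon where only the cis fusion is possible, and carries O8 and O9 differentiated from the start.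

Alternative 3: Ring B is disconnected at C5–C6 and C9–C10 by an intermolecular Diels–Alder reaction. The electron-rich diene A4 would add across C5=C10 of a 2-methylcyclohexenone-type ring A, and acid work-up would give the enedione A3.
- For: it is the most convergent route to the bare cis-decalin with the angular methyl in place, from cheap components. On brevity to the bicyclic core it is stronger than the chosen plan.
- Against: the dienophile is an α-methyl, β-substituted cyclic enone and reacts sluggishly even with activated dienes. Its facial selectivity depends on a remote silyloxy group that is later destroyed. A3 lacks C15, the isopropenyl group and both ring B oxygens in usable form: C15 must be built from the C4 ketone, the isopropenyl group must go onto C7 (the α-carbon of the C8 enone, so no conjugate addition is available), and C9 must be oxygenated. Four stereocentres would then be set one by one by substrate control on a flexible cis-decalin.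
- Comparison: the chosen strategy reaches the ring closure with C4, C5, C7 and C8 already fixed by reagent or chiral-pool control, so only C9 needs adjusting afterwards.

Key step: step 11

Remark: the (R)-configured diarylprolinol silyl ether in step 1 is assigned by the usual iminium shielding model (the (S)-catalyst is predicted to give the (R)-enone), and aldehyde 17 is taken as a purchased reagent, distilled before use.

**Route**

Step 1
Reactants: 1 (E)-but-2-enal (crotonaldehyde); 2 tert-butyl 3-oxobutanoate
Product: 4 (5S)-5-methylcyclohex-2-en-1-one, via Michael adduct 3 (not isolated)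
Conditions: (R)-2-{bis[3,5-bis(trifluoromethyl)phenyl](trimethylsilyloxy)methyl}pyrrolidine (10 mol %), neat, rt; then p-TsOH·H2O (20 mol %), toluene, 80 °C
Reagents that add atoms: none
Why: Iminium-catalysed asymmetric Michael addition of the β-keto ester to the enal sets the methyl-bearing carbon (later C4), because the bulky group of the catalyst blocks one face of the s-trans iminium ion; acid then brings about intramolecular aldol condensation, cleavage of the tert-butyl ester and decarboxylation in the same flask. The (S)-enone is needed because its carbonyl carbon becomes C10 and its α'-carbon becomes C5.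

Step 2
Reactants: 4 (5S)-5-methylcyclohex-2-en-1-one
Product: 7 (5R)-5-methyl-3-(phenylsulfanyl)cyclohex-2-en-1-one, via sulfide ketone 5 (not isolated), via chloro sulfide 6 (not isolated)
Conditions: PhSH, Et3N (cat.), CH2Cl2, 0 °C; then N-chlorosuccinimide, 0 °C to rt; then Et3N
Reagents that add atoms: thiophenol, Sc1ccccc1
Why: Thia-Michael addition, S-chlorination with Pummerer-type shift of chlorine to the sulfur-bearing carbon, and loss of HCl towards the acidic α-position give the vinylogous thioester (β-sulfenylation of an enone). The carbonyl never leaves its carbon, so no symmetrical 1,3-dione can form and the stereocentre is kept; the change of descriptor from S to R is only a change of CIP priorities.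

Step 3
Reactants: 7 (5R)-5-methyl-3-(phenylsulfanyl)cyclohex-2-en-1-one
Product: 9 (5S,6R)-5,6-dimethyl-3-(phenylsulfanyl)cyclohex-2-en-1-one, via lithium dienolate 8 (not isolated)
Conditions: LiN(i-Pr)2, THF, −78 °C; MeI, −78 to 0 °C
Reagents that add atoms: iodomethane, CI
Why: Stork–Danheiser-type kinetic α'-deprotonation of the vinylogous thioester and C-methylation install C14; the methyl group should enter mainly trans to the ring methyl, but this centre becomes trigonal again in step 4, so its configuration does not matter.

Step 4
Reactants: 9 (5S,6R)-5,6-dimethyl-3-(phenylsulfanyl)cyclohex-2-en-1-one; 10 1-bromo-3-methylbut-2-ene (prenyl bromide)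
Product: 12 (5S,6R)-5,6-dimethyl-6-(3-methylbut-2-en-1-yl)-3-(phenylsulfanyl)cyclohex-2-en-1-one, via lithium dienolate 11 (not isolated)
Conditions: LiN(i-Pr)2, THF, −78 °C; then 10, DMPU, −78 °C to rt
Reagents that add atoms: none
Why: The second α'-alkylation of the Stork–Danheiser sequence, with a reactive primary allylic halide, builds the quaternary carbon C5 (bond C5–C6). In the nearly planar dienolate the C15 methyl on C4 is pseudoaxial to escape A(1,2) strain with the enolate methyl, so the bromide approaches from the opposite face and C14 ends up cis to C15.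

Step 5
Reactants: 12 (5S,6R)-5,6-dimethyl-6-(3-methylbut-2-en-1-yl)-3-(phenylsulfanyl)cyclohex-2-en-1-one
Product: 14 (4R,5S)-4,5-dimethyl-4-(3-methylbut-2-en-1-yl)cyclohex-2-en-1-one, via allylic alcohol 13 (not isolated)
Conditions: i-Bu2AlH, toluene, −78 °C; then 2 M aq. HCl, THF, rt
Reagents that add atoms: water, O
Why: Stork–Danheiser transposition: 1,2-hydride addition gives the allylic alcohol, which ionises in acid to a sulfur-stabilised allyl cation; water adds at the thio-substituted carbon and thiophenol is lost, so the carbonyl appears on C2 and the alkene on C10=C1. No stereocentre is touched.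

Step 6
Reactants: 14 (4R,5S)-4,5-dimethyl-4-(3-methylbut-2-en-1-yl)cyclohex-2-en-1-one
Product: 15 (4R,5S)-4-[(2E)-4-hydroxy-3-methylbut-2-en-1-yl]-4,5-dimethylcyclohex-2-en-1-one
Conditions: SeO2 (0.5 equiv), t-BuOOH (3 equiv), CH2Cl2, rt
Reagents that add atoms: selenium dioxide, O=[Se]=O; tert-butyl hydroperoxide, CC(C)(C)OO
Why: Selenium dioxide allylic oxidation (ene reaction, then [2,3]-sigmatropic shift), run with the hydroperoxide as terminal oxidant, hydroxylates a gem-dimethyl trisubstituted alkene at the methyl group trans to the chain and so gives the E allylic alcohol. The ring enone has no allylic hydrogen (C5 is quaternary), and oxidation next to the ketone needs harsher conditions.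

Step 7
Reactants: 15 (4R,5S)-4-[(2E)-4-hydroxy-3-methylbut-2-en-1-yl]-4,5-dimethylcyclohex-2-en-1-one
Product: 16 (4R,5S)-4-[(2E)-4-bromo-3-methylbut-2-en-1-yl]-4,5-dimethylcyclohex-2-en-1-one
Conditions: CBr4, PPh3, CH2Cl2, 0 °C
Reagents that add atoms: carbon tetrabromide, BrC(Br)(Br)Br
Why: Appel reaction of a primary allylic alcohol under neutral conditions; the enone is inert and the alkene geometry is kept.

Step 8
Reactants: 16 (4R,5S)-4-[(2E)-4-bromo-3-methylbut-2-en-1-yl]-4,5-dimethylcyclohex-2-en-1-one; 17 (4S)-2,2-dimethyl-1,3-dioxolane-4-carbaldehyde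
Product: 19 (4R,5S)-4-{(2R,3R)-3-[(4S)-2,2-dimethyl-1,3-dioxolan-4-yl]-3-hydroxy-2-(prop-1-en-2-yl)propyl}-4,5-dimethylcyclohex-2-en-1-one, via allylchromium reagent 18 (not isolated)
Conditions: CrCl2 (4 equiv), 17 (1.5 equiv), THF, 0 °C to rt
Reagents that add atoms: none
Why: Nozaki–Hiyama allylation: CrCl2 inserts into the allylic bromide and the allylchromium reagent adds to the aldehyde through its γ-carbon, which forms C7–C8 and turns the trisubstituted alkene into the isopropenyl group. The chair transition state with the aldehyde residue and the γ-substituent equatorial gives the anti C7/C8 relationship, and Felkin–Anh attack anti to the dioxolane C–O bond of 17 fixes the absolute sense (7R,8R). Aldehydes react much faster than the ring enone with this reagent.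

Step 9
Reactants: 19 (4R,5S)-4-{(2R,3R)-3-[(4S)-2,2-dimethyl-1,3-dioxolan-4-yl]-3-hydroxy-2-(prop-1-en-2-yl)propyl}-4,5-dimethylcyclohex-2-en-1-one
Product: 20 (4R,5S)-4-{(2R,3R)-3-[(tert-butyldimethylsilyl)oxy]-3-[(4S)-2,2-dimethyl-1,3-dioxolan-4-yl]-2-(prop-1-en-2-yl)propyl}-4,5-dimethylcyclohex-2-en-1-one
Conditions: TBSOTf, 2,6-lutidine, CH2Cl2, −78 to 0 °C
Reagents that add atoms: tert-butyldimethylsilyl trifluoromethanesulfonate, CC(C)(C)[Si](C)(C)OS(=O)(=O)C(F)(F)F
Why: Silylation of a hindered secondary alcohol with a silyl triflate and a hindered pyridine base, which is too weak to enolise the enone; the ether masks O8 and keeps it distinct from O9.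

Step 10
Reactants: 20 (4R,5S)-4-{(2R,3R)-3-[(tert-butyldimethylsilyl)oxy]-3-[(4S)-2,2-dimethyl-1,3-dioxolan-4-yl]-2-(prop-1-en-2-yl)propyl}-4,5-dimethylcyclohex-2-en-1-one
Product: 21 (2R,3R)-2-[(tert-butyldimethylsilyl)oxy]-3-{[(1R,6S)-1,6-dimethyl-4-oxocyclohex-2-en-1-yl]methyl}-4-methylpent-4-enal
Conditions: H5IO6, EtOAc, rt
Reagents that add atoms: none
Why: Periodic acid hydrolyses the terminal acetonide and cleaves the liberated 1,2-diol in one operation (glycol cleavage), leaving C9 as the aldehyde. The secondary silyl ether, the enone and the isopropenyl group are inert, and the aldehyde is used at once to avoid epimerisation at C8.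

Step 11
Reactants: 21 (2R,3R)-2-[(tert-butyldimethylsilyl)oxy]-3-{[(1R,6S)-1,6-dimethyl-4-oxocyclohex-2-en-1-yl]methyl}-4-methylpent-4-enal
Product: 22 (4S,5R,7R,8R,9R,10S)-8-[(tert-butyldimethylsilyl)oxy]-9-hydroxyeremophil-11-en-2-one (cis-fused, 9β-hydroxyl)
Conditions: divided cell, glassy-carbon cathode, Pt anode, Et4NOTs (0.2 M), CH2(CO2Me)2 (2 equiv), MeCN, −2.1 V vs SCE, rt, 5 mM substrate, about 2 F/mol
Reagents that add atoms: none
Why: At the cathode the enone, which accepts an electron at a less negative potential than the saturated aldehyde, is reduced to its radical anion; its β-carbon C10 adds to the tethered C9 carbonyl carbon, and a second electron and two protons from dimethyl malonate (recovered unchanged on work-up) give the γ-hydroxy ketone. The closest known reaction type is the electroreductive cyclisation of enones and enoates onto tethered aldehydes and ketones (ketyl–olefin-type coupling). Ring B closes in a 6-exo-trig mode with respect to the C9=O bond, through a chair in which the C7 isopropenyl and C8 silyloxy groups are equatorial. C10 is controlled by the tether: the chain starts at C5 and can reach only the face of C10 that it already occupies, so H10 ends up cis to C14 (cis-decalin, 10S). C9 is controlled by no enforced element: an aldehyde oxygen placed pseudo-equatorial, away from the syn-axial C4 and anti to the reduced enone, leads to the 9β (9R) alcohol shown, whereas a Felkin–Anh preference would favour attack on the other aldehyde face. Either outcome is acceptable, because C9 becomes trigonal in step 13. The step needs reduction of the enone before the aldehyde (controlled potential), ring closure before hydrodimerisation (high dilution), and protonation of electrogenerated bases before they epimerise C8 (malonate buffer); the silyl ether is a poor leaving group, so loss of O8 is not expected.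

Step 12
Reactants: 22 (4S,5R,7R,8R,9R,10S)-8-[(tert-butyldimethylsilyl)oxy]-9-hydroxyeremophil-11-en-2-one
Product: 23 (4S,5R,7R,8R,9R,10S)-8-[(tert-butyldimethylsilyl)oxy]-2,2-(ethylenedioxy)eremophil-11-en-9-ol
Conditions: HOCH2CH2OH, PPTS, benzene, reflux (Dean–Stark)
Reagents that add atoms: ethane-1,2-diol, OCCO
Why: Acid-catalysed ketalisation of the unhindered C2 ketone with azeotropic removal of water; it is needed so that C9 can pass through a ketone without a second, more reactive ketone in the molecule. The mild pyridinium acid leaves the silyl ether and the isopropenyl group untouched.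

Step 13
Reactants: 23 (4S,5R,7R,8R,9R,10S)-8-[(tert-butyldimethylsilyl)oxy]-2,2-(ethylenedioxy)eremophil-11-en-9-ol
Product: 24 (4S,5R,7R,8R,10S)-8-[(tert-butyldimethylsilyl)oxy]-2,2-(ethylenedioxy)eremophil-11-en-9-one
Conditions: Dess–Martin periodinane, NaHCO3, CH2Cl2, 0 °C to rt
Reagents that add atoms: none
Why: Dess–Martin oxidation under buffered, non-enolising conditions converts the C9 carbinol, whichever way it is configured, into the ketone without epimerising C8 or C10.

Step 14
Reactants: 24 (4S,5R,7R,8R,10S)-8-[(tert-butyldimethylsilyl)oxy]-2,2-(ethylenedioxy)eremophil-11-en-9-one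
Product: 25 (4S,5R,7R,8R,9S,10S)-8-[(tert-butyldimethylsilyl)oxy]-2,2-(ethylenedioxy)eremophil-11-en-9-ol
Conditions: LiBH(s-Bu)3, THF, −78 °C; AcOH quench at −78 °C
Reagents that add atoms: none
Why: Bulky-hydride reduction of a conformationally locked cyclohexanone: ring B keeps the chair with the C7 and C8 groups equatorial, and the axial trajectory on the α face is blocked by the syn-axial C4–C5 bond and by ring A folded under it. Hydride therefore arrives equatorially from the convex β face and gives the axial 9α alcohol (9S), cis to O8. The cold acidic quench avoids migration of the silyl group to the new alkoxide.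

Step 15
Reactants: 25 (4S,5R,7R,8R,9S,10S)-8-[(tert-butyldimethylsilyl)oxy]-2,2-(ethylenedioxy)eremophil-11-en-9-ol; 26 (E)-2-methylbut-2-enoic acid (tiglic acid)
Product: 27 (4S,5R,7R,8R,9S,10S)-8-[(tert-butyldimethylsilyl)oxy]-2,2-(ethylenedioxy)eremophil-11-en-9-yl (E)-2-methylbut-2-enoate
Conditions: 26, 2,4,6-Cl3C6H2COCl, Et3N, THF, rt; then 25, DMAP, toluene, 70 °C
Reagents that add atoms: none
Why: Yamaguchi esterification: the mixed anhydride of tiglic acid, activated by DMAP, acylates the hindered axial hydroxyl; the E geometry of the trisubstituted double bond is the stable one and is kept.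

Step 16
Reactants: 27 (4S,5R,7R,8R,9S,10S)-8-[(tert-butyldimethylsilyl)oxy]-2,2-(ethylenedioxy)eremophil-11-en-9-yl (E)-2-methylbut-2-enoate
Product: 28 (4S,5R,7R,8R,9S,10S)-2,2-(ethylenedioxy)-8-hydroxyeremophil-11-en-9-yl (E)-2-methylbut-2-enoate
Conditions: HF·pyridine, pyridine, THF, 0 °C to rt
Reagents that add atoms: none
Why: Fluoride cleavage of the secondary silyl ether under buffered, slightly acidic conditions, where base-promoted migration of the tigloyl group from O9 to the freed O8 is slow; the dioxolane and both alkenes survive.

Step 17
Reactants: 28 (4S,5R,7R,8R,9S,10S)-2,2-(ethylenedioxy)-8-hydroxyeremophil-11-en-9-yl (E)-2-methylbut-2-enoate; 29 (2R)-2-methylbutanoic acid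
Product: 30 (4S,5R,7R,8R,9S,10S)-2,2-(ethylenedioxy)-8-{[(2R)-2-methylbutanoyl]oxy}eremophil-11-en-9-yl (E)-2-methylbut-2-enoate
Conditions: 29, 2,4,6-Cl3C6H2COCl, Et3N, THF, 0 °C; then 28, DMAP, toluene, rt
Reagents that add atoms: none
Why: Yamaguchi esterification of the equatorial C8 hydroxyl, carried out directly after step 16; the mixed anhydride reacts through an acylpyridinium ion and not through a ketene, so the α-stereocentre of the acid should be retained.

Step 18
Reactants: 30 (4S,5R,7R,8R,9S,10S)-2,2-(ethylenedioxy)-8-{[(2R)-2-methylbutanoyl]oxy}eremophil-11-en-9-yl (E)-2-methylbut-2-enoate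
Product: 31 CNP0312791.1, (4S,5R,7R,8R,9S,10S)-8-{[(2R)-2-methylbutanoyl]oxy}-2-oxoeremophil-11-en-9-yl (E)-2-methylbut-2-enoate
Conditions: 1 M aq. HCl, THF, rt
Reagents that add atoms: water, O
Why: Acid-catalysed hydrolysis of the dioxolane releases the C2 ketone; with no free hydroxyl left, acyl migration cannot occur, and the esters and the isopropenyl group tolerate dilute acid at room temperature.

**Compound list**

1 | (E)-but-2-enal (crotonaldehyde) | C/C=C/C=O | starting material
2 | tert-butyl 3-oxobutanoate | CC(=O)CC(=O)OC(C)(C)C | starting material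
3 | tert-butyl (3S)-2-acetyl-3-methyl-5-oxopentanoate (C2 epimers) | C[C@H](C(C(C)=O)C(=O)OC(C)(C)C)CC=O | intermediate (not isolated)
4 | (5S)-5-methylcyclohex-2-en-1-one | C[C@H]1CC=CC(=O)C1 | intermediate
5 | (5R)-5-methyl-3-(phenylsulfanyl)cyclohexan-1-one (C3 epimers) | C[C@H]1CC(Sc2ccccc2)CC(=O)C1 | intermediate (not isolated)
6 | (5R)-3-chloro-5-methyl-3-(phenylsulfanyl)cyclohexan-1-one (C3 epimers) | C[C@H]1CC(Cl)(Sc2ccccc2)CC(=O)C1 | intermediate (not isolated)
7 | (5R)-5-methyl-3-(phenylsulfanyl)cyclohex-2-en-1-one | C[C@H]1CC(Sc2ccccc2)=CC(=O)C1 | intermediate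
8 | lithium (3S)-3-methyl-5-(phenylsulfanyl)cyclohexa-1,5-dien-1-olate | [Li+].C[C@H]1CC(Sc2ccccc2)=CC([O-])=C1 | intermediate (not isolated)
9 | (5S,6R)-5,6-dimethyl-3-(phenylsulfanyl)cyclohex-2-en-1-one | C[C@H]1CC(Sc2ccccc2)=CC(=O)[C@@H]1C | intermediate
10 | 1-bromo-3-methylbut-2-ene (prenyl bromide) | CC(C)=CCBr | starting material
11 | lithium (3S)-2,3-dimethyl-5-(phenylsulfanyl)cyclohexa-1,5-dien-1-olate | [Li+].C[C@H]1CC(Sc2ccccc2)=CC([O-])=C1C | intermediate (not isolated)
12 | (5S,6R)-5,6-dimethyl-6-(3-methylbut-2-en-1-yl)-3-(phenylsulfanyl)cyclohex-2-en-1-one | C[C@H]1CC(Sc2ccccc2)=CC(=O)[C@]1(C)CC=C(C)C | intermediate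
13 | (5S,6R)-5,6-dimethyl-6-(3-methylbut-2-en-1-yl)-3-(phenylsulfanyl)cyclohex-2-en-1-ol (C1 epimers) | C[C@H]1CC(Sc2ccccc2)=CC(O)[C@]1(C)CC=C(C)C | intermediate (not isolated)
14 | (4R,5S)-4,5-dimethyl-4-(3-methylbut-2-en-1-yl)cyclohex-2-en-1-one | C[C@H]1CC(=O)C=C[C@]1(C)CC=C(C)C | intermediate
15 | (4R,5S)-4-[(2E)-4-hydroxy-3-methylbut-2-en-1-yl]-4,5-dimethylcyclohex-2-en-1-one | C[C@H]1CC(=O)C=C[C@]1(C)C/C=C(\C)CO | intermediate
16 | (4R,5S)-4-[(2E)-4-bromo-3-methylbut-2-en-1-yl]-4,5-dimethylcyclohex-2-en-1-one | C[C@H]1CC(=O)C=C[C@]1(C)C/C=C(\C)CBr | intermediate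
17 | (4S)-2,2-dimethyl-1,3-dioxolane-4-carbaldehyde ((S)-glyceraldehyde acetonide) | O=C[C@@H]1COC(C)(C)O1 | starting material
18 | dichloro{(2E)-4-[(1R,6S)-1,6-dimethyl-4-oxocyclohex-2-en-1-yl]-2-methylbut-2-en-1-yl}chromium (allylchromium reagent) | C[C@H]1CC(=O)C=C[C@]1(C)C/C=C(\C)C[Cr](Cl)Cl | intermediate (not isolated)
19 | (4R,5S)-4-{(2R,3R)-3-[(4S)-2,2-dimethyl-1,3-dioxolan-4-yl]-3-hydroxy-2-(prop-1-en-2-yl)propyl}-4,5-dimethylcyclohex-2-en-1-one | C=C(C)[C@@H](C[C@@]1(C)C=CC(=O)C[C@@H]1C)[C@@H](O)[C@@H]2COC(C)(C)O2 | intermediate
20 | (4R,5S)-4-{(2R,3R)-3-[(tert-butyldimethylsilyl)oxy]-3-[(4S)-2,2-dimethyl-1,3-dioxolan-4-yl]-2-(prop-1-en-2-yl)propyl}-4,5-dimethylcyclohex-2-en-1-one | C=C(C)[C@@H](C[C@@]1(C)C=CC(=O)C[C@@H]1C)[C@@H](O[Si](C)(C)C(C)(C)C)[C@@H]2COC(C)(C)O2 | intermediate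
21 | (2R,3R)-2-[(tert-butyldimethylsilyl)oxy]-3-{[(1R,6S)-1,6-dimethyl-4-oxocyclohex-2-en-1-yl]methyl}-4-methylpent-4-enal | C=C(C)[C@@H](C[C@@]1(C)C=CC(=O)C[C@@H]1C)[C@@H](O[Si](C)(C)C(C)(C)C)C=O | intermediate
22 | (4S,5R,7R,8R,9R,10S)-8-[(tert-butyldimethylsilyl)oxy]-9-hydroxyeremophil-11-en-2-one | C=C(C)[C@H]1C[C@@]2(C)[C@H](CC(=O)C[C@@H]2C)[C@@H](O)[C@@H]1O[Si](C)(C)C(C)(C)C | intermediate
23 | (4S,5R,7R,8R,9R,10S)-8-[(tert-butyldimethylsilyl)oxy]-2,2-(ethylenedioxy)eremophil-11-en-9-ol | C=C(C)[C@H]1C[C@@]2(C)[C@H](CC3(OCCO3)C[C@@H]2C)[C@@H](O)[C@@H]1O[Si](C)(C)C(C)(C)C | intermediate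
24 | (4S,5R,7R,8R,10S)-8-[(tert-butyldimethylsilyl)oxy]-2,2-(ethylenedioxy)eremophil-11-en-9-one | C=C(C)[C@H]1C[C@@]2(C)[C@H](CC3(OCCO3)C[C@@H]2C)C(=O)[C@@H]1O[Si](C)(C)C(C)(C)C | intermediate
25 | (4S,5R,7R,8R,9S,10S)-8-[(tert-butyldimethylsilyl)oxy]-2,2-(ethylenedioxy)eremophil-11-en-9-ol | C=C(C)[C@H]1C[C@@]2(C)[C@H](CC3(OCCO3)C[C@@H]2C)[C@H](O)[C@@H]1O[Si](C)(C)C(C)(C)C | intermediate
26 | (E)-2-methylbut-2-enoic acid (tiglic acid) | C/C=C(\C)C(=O)O | starting material
27 | (4S,5R,7R,8R,9S,10S)-8-[(tert-butyldimethylsilyl)oxy]-2,2-(ethylenedioxy)eremophil-11-en-9-yl (E)-2-methylbut-2-enoate | C=C(C)[C@H]1C[C@@]2(C)[C@H](CC3(OCCO3)C[C@@H]2C)[C@H](OC(=O)/C(C)=C/C)[C@@H]1O[Si](C)(C)C(C)(C)C | intermediate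
28 | (4S,5R,7R,8R,9S,10S)-2,2-(ethylenedioxy)-8-hydroxyeremophil-11-en-9-yl (E)-2-methylbut-2-enoate | C=C(C)[C@H]1C[C@@]2(C)[C@H](CC3(OCCO3)C[C@@H]2C)[C@H](OC(=O)/C(C)=C/C)[C@@H]1O | intermediate
29 | (2R)-2-methylbutanoic acid | CC[C@@H](C)C(=O)O | starting material
30 | (4S,5R,7R,8R,9S,10S)-2,2-(ethylenedioxy)-8-{[(2R)-2-methylbutanoyl]oxy}eremophil-11-en-9-yl (E)-2-methylbut-2-enoate | C=C(C)[C@H]1C[C@@]2(C)[C@H](CC3(OCCO3)C[C@@H]2C)[C@H](OC(=O)/C(C)=C/C)[C@@H]1OC(=O)[C@H](C)CC | intermediate
31 | CNP0312791.1, (4S,5R,7R,8R,9S,10S)-8-{[(2R)-2-methylbutanoyl]oxy}-2-oxoeremophil-11-en-9-yl (E)-2-methylbut-2-enoate | C=C(C)[C@H]1C[C@@]2(C)[C@H](CC(=O)C[C@@H]2C)[C@H](OC(=O)/C(C)=C/C)[C@@H]1OC(=O)[C@H](C)CC | target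

**Step count and least certain steps**

Total step count: 18. Longest linear sequence: 18 steps (from 1 and 2 to 31); the other starting materials 10, 17, 26 and 29 enter as purchased reagents.

Step 11 (key step). The likely failures are intermolecular hydrodimerisation or plain saturation of the enone in place of ring closure, competing reduction at the aldehyde, and base-induced epimerisation next to the aldehyde; incomplete face selectivity at C9 is tolerated by design. The fallback forms the same C9–C10 bond by polarity inversion of the aldehyde instead of reduction of the enone. It sets out from 21: an intramolecular Stetter reaction (bicyclic N-pentafluorophenyl triazolium tetrafluoroborate precatalyst, Et3N, toluene, rt) adds the acyl-anion equivalent at C9 to C10, again only on the face of the tether, and gives (4S,5R,7R,8R,10S)-8-[(tert-butyldimethylsilyl)oxy]eremophil-11-ene-2,9-dione F1 directly at the ketone oxidation level. Selective ketalisation of the unhindered C2 carbonyl (ethane-1,2-diol, PPTS, benzene, reflux), which the flanked and α-oxygenated C9 carbonyl should resist, returns to the route at 24.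

Step 8. The likely failure is poor facial discrimination at the aldehyde, or erosion of the anti preference because the allylchromium species reacts through a loosely organised transition state, which would give mixtures at C7 and C8. The fallback sets out from 16: palladium-catalysed borylation (B2pin2, Pd2(dba)3, DMSO, 50 °C) gives the allylboronate (4R,5S)-4,5-dimethyl-4-[(2E)-3-methyl-4-(4,4,5,5-tetramethyl-1,3,2-dioxaborolan-2-yl)but-2-en-1-yl]cyclohex-2-en-1-one F2. This adds to 17 (toluene, rt, if needed with a chiral BINOL-derived phosphoric acid to reinforce the facial bias) through a closed six-membered chair, in which the E geometry is translated strictly into the anti relationship, and returns to the route at 19.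

Step 15. The likely failure is slow acyl transfer to the axial, doubly flanked C9 hydroxyl, with silyl migration or elimination taking over under forcing conditions. The fallback sets out from 25: acylation with the much more reactive 2-(diethoxyphosphoryl)propanoic acid (DCC, DMAP cat., CH2Cl2) gives (4S,5R,7R,8R,9S,10S)-8-[(tert-butyldimethylsilyl)oxy]-2,2-(ethylenedioxy)eremophil-11-en-9-yl 2-(diethoxyphosphoryl)propanoate F3. A Horner–Wadsworth–Emmons reaction with acetaldehyde (LiCl, DBU, MeCN) then builds the E-configured tiglate on the oxygen and returns to the route at 27.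

Step 6. The likely failure is over-oxidation of the allylic alcohol to the enal, oxidation next to the ring ketone, or incomplete conversion. The fallback avoids the late C–H oxidation and sets out from 9: its dienolate 11 is alkylated with the known, pre-oxidised electrophile (E)-[(4-bromo-2-methylbut-2-en-1-yl)oxy](tert-butyl)dimethylsilane F4 to give (5S,6R)-6-[(2E)-4-{[tert-butyl(dimethyl)silyl]oxy}-3-methylbut-2-en-1-yl]-5,6-dimethyl-3-(phenylsulfanyl)cyclohex-2-en-1-one F5. Reduction with i-Bu2AlH and treatment with 2 M aq. HCl in THF, continued until the primary allylic silyl ether is also cleaved, returns to the route at 15.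

**Further compounds**

F1 | step 11 | (4S,5R,7R,8R,10S)-8-[(tert-butyldimethylsilyl)oxy]eremophil-11-ene-2,9-dione | C=C(C)[C@H]1C[C@@]2(C)[C@H](CC(=O)C[C@@H]2C)C(=O)[C@@H]1O[Si](C)(C)C(C)(C)C
F2 | step 8 | (4R,5S)-4,5-dimethyl-4-[(2E)-3-methyl-4-(4,4,5,5-tetramethyl-1,3,2-dioxaborolan-2-yl)but-2-en-1-yl]cyclohex-2-en-1-one | C[C@H]1CC(=O)C=C[C@]1(C)C/C=C(\C)CB2OC(C)(C)C(C)(C)O2
F3 | step 15 | (4S,5R,7R,8R,9S,10S)-8-[(tert-butyldimethylsilyl)oxy]-2,2-(ethylenedioxy)eremophil-11-en-9-yl 2-(diethoxyphosphoryl)propanoate | C=C(C)[C@H]1C[C@@]2(C)[C@H](CC3(OCCO3)C[C@@H]2C)[C@H](OC(=O)C(C)P(=O)(OCC)OCC)[C@@H]1O[Si](C)(C)C(C)(C)C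
F4 | step 6 | (E)-[(4-bromo-2-methylbut-2-en-1-yl)oxy](tert-butyl)dimethylsilane | BrC/C=C(\C)CO[Si](C)(C)C(C)(C)C
F5 | step 6 | (5S,6R)-6-[(2E)-4-{[tert-butyl(dimethyl)silyl]oxy}-3-methylbut-2-en-1-yl]-5,6-dimethyl-3-(phenylsulfanyl)cyclohex-2-en-1-one | C[C@H]1CC(Sc2ccccc2)=CC(=O)[C@]1(C)C/C=C(\C)CO[Si](C)(C)C(C)(C)C
A1 | alternative 1 | cis-fused bicyclic γ-lactone (C6 carbonyl bonded to O9) with ring A as its C2 tert-butyldimethylsilyl enol ether, a C8 silyl ether and a dioxolane-masked methyl ketone side chain | O=C1[C@@]2(C)[C@H](C=C(O[Si](C)(C)C(C)(C)C)C[C@@H]2C)[C@H](O1)[C@@H](CC3(C)OCCO3)O[Si](C)(C)C(C)(C)C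
A2 | alternative 2 | cis-decalin with C14 on C5, a C7 acetyl group, a C8/C9 acetonide and a C2 dioxolane | CC(=O)[C@H]1C[C@@]2(C)[C@H](CC3(OCCO3)C[C@@H]2C)[C@H](OC4(C)C)[C@@H]1O4
A3 | alternative 3 | cis-fused bicyclic enedione with a C6=C7–C8 enone, a C4 ketone, a C2 silyl ether and the angular methyl C14 | C1=C[C@@]2(C)[C@H](C[C@H](O[Si](C)(C)C(C)(C)C)CC2=O)CC1=O
A4 | alternative 3 | (E)-1-methoxy-3-(trimethylsilyloxy)buta-1,3-diene | CO/C=C/C(=C)O[Si](C)(C)C
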